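**Retrosynthetic overview** (oxolane numbering of the target: C-2 = CH2, C-3 bears the aroyl group, C-4 bears CH2OH, C-5 bears the dimethoxyphenyl group)
1. Target 13 ⇐ diol 12 (oxidation of the benzylic alcohol only) ⇐ cis-fused furofuranone 11 (LiAlH4); the ketone and the CH2OH are stored together as a γ-lactone (ring B).
2. 11 ⇐ bicyclic dihydrofuran 10 by syn hydrogenation from the convex face, which sets C-4 and C-5 cis to C-3.
3. 10 ⇐ acylcyclopropane 8 by Cloke–Wilson ring expansion (oxolane ring A, O-1–C-2 bond) ⇐ allyl β-keto ester 6 by oxidative cyclisation: the keto-ester α-carbon, oxidised by Mn(OAc)3 from enolate to electrophilic radical, bonds to the internal vinyl carbon (C-3–C-4 bond).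
4. 6 ⇐ (S)-allylic alcohol 4 + keto ester 5 (transesterification); 4 ⇐ aldehyde 1 by catalytic asymmetric vinylation; the S carbinol relays chirality to C-3 and is erased in the last step.
5. Ring order: lactone ring B and a cyclopropane (step 3), oxolane ring A (step 4), ring B opened (step 6).

Assumption: the SMILES is read as the all-cis isomer, [(3R,4R,5R)-5-(3,4-dimethoxyphenyl)-4-(hydroxymethyl)oxolan-3-yl](3,4,5-trimethoxyphenyl)methanone.

**Step 1**
Reactants: 1 3,4,5-trimethoxybenzaldehyde; 2 vinylmagnesium bromide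
Product: 4 (S)-1-(3,4,5-trimethoxyphenyl)prop-2-en-1-ol, via divinylzinc 3 (not isolated)
Conditions: 2 (2.4 equiv), ZnCl2 (1.2 equiv), Et2O/1,4-dioxane, 0 °C, filter off Mg salts; then 1, (−)-MIB [(2S)-3-exo-morpholinoisoborneol, 4 mol%], toluene, 0 °C; aq. NH4Cl
Reagents that add atoms: none
Why: Amino-alcohol-catalysed enantioselective addition of an organozinc to an aldehyde: the zinc alkoxide of (−)-MIB delivers the vinyl group to the same aldehyde face as it delivers ethyl from Et2Zn (which gives S-1-arylpropanols), so the S carbinol is set (about 90–95% ee expected; crystalline 8 is recrystallised to raise it).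

**Step 2**
Reactants: 4 (S)-1-(3,4,5-trimethoxyphenyl)prop-2-en-1-ol; 5 ethyl 3-(3,4-dimethoxyphenyl)-3-oxopropanoate
Product: 6 (S)-1-(3,4,5-trimethoxyphenyl)prop-2-en-1-yl 3-(3,4-dimethoxyphenyl)-3-oxopropanoate
Conditions: 5 (1.3 equiv), DMAP (0.2 equiv), toluene, 105 °C, 4 Å molecular sieves (removal of EtOH)
Reagents that add atoms: none
Why: DMAP-catalysed transesterification of a β-keto ester under neutral conditions; only the acyl–oxygen bond is exchanged, so the carbinol C–O bond and its S configuration are retained.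

**Step 3**
Reactants: 6 (S)-1-(3,4,5-trimethoxyphenyl)prop-2-en-1-yl 3-(3,4-dimethoxyphenyl)-3-oxopropanoate
Product: 8 (1R,4S,5S)-1-(3,4-dimethoxybenzoyl)-4-(3,4,5-trimethoxyphenyl)-3-oxabicyclo[3.1.0]hexan-2-one, via primary alkyl radical 7 (not isolated)
Conditions: Mn(OAc)3·2H2O (2.2 equiv), Cu(OAc)2·H2O (0.5 equiv), KOAc (2 equiv), degassed AcOH, 25–40 °C
Reagents that add atoms: none
Why: Oxidative radical cyclisation–cyclopropanation of an allyl β-keto ester: Mn(OAc)3 oxidises the enolised keto ester by one electron, so its α-carbon (normally a nucleophile) adds as an electrophilic radical 5-exo-trig to the internal alkene carbon to give radical 7, which divalent copper oxidises so that the enol carbon closes the three-membered ring; the aryl group on the S carbinol sits pseudo-equatorial in the chair-like transition state, so the new ring-fusion centre C-5 forms trans to it (S), and the cyclopropane can only be cis-fused (C-1 R); any product closed through oxygen is already 10 and converges in step 4.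

**Step 4**
Reactants: 8 (1R,4S,5S)-1-(3,4-dimethoxybenzoyl)-4-(3,4,5-trimethoxyphenyl)-3-oxabicyclo[3.1.0]hexan-2-one
Product: 10 (4S,5R)-8-(3,4-dimethoxyphenyl)-4-(3,4,5-trimethoxyphenyl)-3,7-dioxabicyclo[3.3.0]oct-1(8)-en-2-one, via iodomethyl enolate 9 (not isolated)
Conditions: NaI (0.3 equiv), DMF, 80 °C
Reagents that add atoms: none
Why: Nucleophile-catalysed Cloke–Wilson rearrangement: iodide opens the doubly activated cyclopropane at its CH2 group to give enolate 9, whose ketone oxygen displaces iodide (5-exo-tet) to form the push–pull dihydrofuran; the carbinol centre and C-5 are untouched and C-1 becomes sp2.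

**Step 5**
Reactants: 10 (4S,5R)-8-(3,4-dimethoxyphenyl)-4-(3,4,5-trimethoxyphenyl)-3,7-dioxabicyclo[3.3.0]oct-1(8)-en-2-one
Product: 11 (1S,4S,5R,8R)-8-(3,4-dimethoxyphenyl)-4-(3,4,5-trimethoxyphenyl)-3,7-dioxabicyclo[3.3.0]octan-2-one
Conditions: H2 (3 atm), 5% Rh/Al2O3, EtOAc, 25 °C
Reagents that add atoms: none
Why: Heterogeneous syn hydrogenation of a tetrasubstituted enol-ether double bond: both hydrogens add from the convex face (the face of H-5), since only a cis-fused lactone can form, which pushes the dimethoxyphenyl group to the concave face and gives the all-cis oxolane (C-1 S, C-8 R); Rh is chosen because it hardly cleaves benzylic C–O bonds.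

**Step 6**
Reactants: 11 (1S,4S,5R,8R)-8-(3,4-dimethoxyphenyl)-4-(3,4,5-trimethoxyphenyl)-3,7-dioxabicyclo[3.3.0]octan-2-one
Product: 12 (S)-[(3R,4R,5R)-5-(3,4-dimethoxyphenyl)-4-(hydroxymethyl)oxolan-3-yl](3,4,5-trimethoxyphenyl)methanol
Conditions: LiAlH4 (2 equiv), THF, 0 °C; Na2SO4·10H2O quench
Reagents that add atoms: none
Why: Hydride reduction of a lactone to a 1,4-diol; no stereocentre is touched and the work-up is kept neutral so the diol does not cyclise.

**Step 7**
Reactants: 12 (S)-[(3R,4R,5R)-5-(3,4-dimethoxyphenyl)-4-(hydroxymethyl)oxolan-3-yl](3,4,5-trimethoxyphenyl)methanol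
Product: 13 [(3R,4R,5R)-5-(3,4-dimethoxyphenyl)-4-(hydroxymethyl)oxolan-3-yl](3,4,5-trimethoxyphenyl)methanone
Conditions: activated MnO2 (15 equiv), CH2Cl2, 25 °C; filter through Celite
Reagents that add atoms: none
Why: Chemoselective oxidation of a benzylic alcohol on activated MnO2 under neutral conditions, which leaves the primary aliphatic alcohol and the epimerisable α-centre of the new ketone untouched; the carbinol centre that relayed chirality is erased.

**Compound list**
1 | 3,4,5-trimethoxybenzaldehyde | COc1cc(C=O)cc(OC)c1OC | starting material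
2 | vinylmagnesium bromide | C=C[Mg]Br | starting material
3 | divinylzinc | C=C[Zn]C=C | intermediate (not isolated)
4 | (S)-1-(3,4,5-trimethoxyphenyl)prop-2-en-1-ol | C=C[C@H](O)c1cc(OC)c(OC)c(OC)c1 | intermediate
5 | ethyl 3-(3,4-dimethoxyphenyl)-3-oxopropanoate | CCOC(=O)CC(=O)c1ccc(OC)c(OC)c1 | starting material
6 | (S)-1-(3,4,5-trimethoxyphenyl)prop-2-en-1-yl 3-(3,4-dimethoxyphenyl)-3-oxopropanoate | C=C[C@H](OC(=O)CC(=O)c1ccc(OC)c(OC)c1)c1cc(OC)c(OC)c(OC)c1 | intermediate
7 | [(2S,3S)-4-(3,4-dimethoxybenzoyl)-5-oxo-2-(3,4,5-trimethoxyphenyl)oxolan-3-yl]methyl radical | [CH2][C@@H]1[C@@H](c2cc(OC)c(OC)c(OC)c2)OC(=O)C1C(=O)c1ccc(OC)c(OC)c1 | intermediate (not isolated)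
8 | (1R,4S,5S)-1-(3,4-dimethoxybenzoyl)-4-(3,4,5-trimethoxyphenyl)-3-oxabicyclo[3.1.0]hexan-2-one | O=C1O[C@H](c3cc(OC)c(OC)c(OC)c3)[C@H]2C[C@@]12C(=O)c4ccc(OC)c(OC)c4 | intermediate
9 | sodium enolate of (4S,5S)-3-(3,4-dimethoxybenzoyl)-4-(iodomethyl)-5-(3,4,5-trimethoxyphenyl)oxolan-2-one | [Na+].[O-]C(c4ccc(OC)c(OC)c4)=C1C(=O)O[C@H](c3cc(OC)c(OC)c(OC)c3)[C@H]1CI | intermediate (not isolated)
10 | (4S,5R)-8-(3,4-dimethoxyphenyl)-4-(3,4,5-trimethoxyphenyl)-3,7-dioxabicyclo[3.3.0]oct-1(8)-en-2-one | O=C1O[C@H](c3cc(OC)c(OC)c(OC)c3)[C@H]2COC(c4ccc(OC)c(OC)c4)=C12 | intermediate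
11 | (1S,4S,5R,8R)-8-(3,4-dimethoxyphenyl)-4-(3,4,5-trimethoxyphenyl)-3,7-dioxabicyclo[3.3.0]octan-2-one | O=C1O[C@H](c3cc(OC)c(OC)c(OC)c3)[C@H]2CO[C@@H](c4ccc(OC)c(OC)c4)[C@@H]12 | intermediate
12 | (S)-[(3R,4R,5R)-5-(3,4-dimethoxyphenyl)-4-(hydroxymethyl)oxolan-3-yl](3,4,5-trimethoxyphenyl)methanol | COc1ccc([C@@H]2OC[C@H]([C@H](O)c3cc(OC)c(OC)c(OC)c3)[C@@H]2CO)cc1OC | intermediate
13 | [(3R,4R,5R)-5-(3,4-dimethoxyphenyl)-4-(hydroxymethyl)oxolan-3-yl](3,4,5-trimethoxyphenyl)methanone | COc1ccc([C@@H]2OC[C@H](C(=O)c3cc(OC)c(OC)c(OC)c3)[C@@H]2CO)cc1OC | target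

**Totals**
Total step count: 7. Longest linear sequence: 7 steps (1 → 13).

**Three steps most likely to fail**

Step 3 is the riskiest. The benzylic allylic ester may solvolyse in AcOH, the primary radical may attack an arene instead of closing, and the trans:cis ratio at C-4/C-5 may be modest. The cis isomer must be removed at 8, because after the last step it would give the enantiomer of the target. The fallback sets out from 6 and replaces the radical by a carbenoid. Diazo transfer with 4-acetamidobenzenesulfonyl azide and Et3N in MeCN gives (S)-1-(3,4,5-trimethoxyphenyl)prop-2-en-1-yl 2-diazo-3-(3,4-dimethoxyphenyl)-3-oxopropanoate F1. Rh2(OAc)4 (1 mol%) in CH2Cl2 at 40 °C then effects intramolecular cyclopropanation of the vinyl group, and the route is rejoined at 8.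

Step 5 may stall on the tetrasubstituted push–pull alkene, or may go on to reduce an arene or cleave a benzylic C–O bond. The fallback sets out from 10 and uses ionic hydrogenation in place of surface hydrogenation. TFA in CH2Cl2 at −20 to 0 °C protonates C-1 to give the cis-fused oxocarbenium salt (1S,4S,5R)-8-(3,4-dimethoxyphenyl)-2-oxo-4-(3,4,5-trimethoxyphenyl)-3,7-dioxabicyclo[3.3.0]oct-7-en-7-ium trifluoroacetate F2. Et3SiH then delivers hydride to its convex face, so the aryl group again ends up endo, and the route is rejoined at 11.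

Step 7 may be sluggish at the hindered carbinol, or the product may epimerise at C-3 on long contact with the oxidant. The fallback sets out from 12 and separates the two hydroxyl groups by protection. TBSCl and imidazole in CH2Cl2 at 0 °C silylate the primary alcohol to give (S)-[(3R,4R,5R)-4-{[tert-butyl(dimethyl)silyl]oxymethyl}-5-(3,4-dimethoxyphenyl)oxolan-3-yl](3,4,5-trimethoxyphenyl)methanol F3. Dess–Martin periodinane with NaHCO3 in CH2Cl2 gives [(3R,4R,5R)-4-{[tert-butyl(dimethyl)silyl]oxymethyl}-5-(3,4-dimethoxyphenyl)oxolan-3-yl](3,4,5-trimethoxyphenyl)methanone F4. HF·pyridine in THF at 0 °C removes the silyl group without base, and the route is rejoined at 13.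

**Further compounds**
F1 | step 3 | (S)-1-(3,4,5-trimethoxyphenyl)prop-2-en-1-yl 2-diazo-3-(3,4-dimethoxyphenyl)-3-oxopropanoate | C=C[C@H](OC(=O)C(=[N+]=[N-])C(=O)c1ccc(OC)c(OC)c1)c1cc(OC)c(OC)c(OC)c1
F2 | step 5 | (1S,4S,5R)-8-(3,4-dimethoxyphenyl)-2-oxo-4-(3,4,5-trimethoxyphenyl)-3,7-dioxabicyclo[3.3.0]oct-7-en-7-ium trifluoroacetate | O=C1O[C@H](c3cc(OC)c(OC)c(OC)c3)[C@H]2C[O+]=C(c4ccc(OC)c(OC)c4)[C@@H]12.[O-]C(=O)C(F)(F)F
F3 | step 7 | (S)-[(3R,4R,5R)-4-{[tert-butyl(dimethyl)silyl]oxymethyl}-5-(3,4-dimethoxyphenyl)oxolan-3-yl](3,4,5-trimethoxyphenyl)methanol | COc1ccc([C@@H]2OC[C@H]([C@H](O)c3cc(OC)c(OC)c(OC)c3)[C@@H]2CO[Si](C)(C)C(C)(C)C)cc1OC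
F4 | step 7 | [(3R,4R,5R)-4-{[tert-butyl(dimethyl)silyl]oxymethyl}-5-(3,4-dimethoxyphenyl)oxolan-3-yl](3,4,5-trimethoxyphenyl)methanone | COc1ccc([C@@H]2OC[C@H](C(=O)c3cc(OC)c(OC)c(OC)c3)[C@@H]2CO[Si](C)(C)C(C)(C)C)cc1OC
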